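**Plan** (target numbering: O1–O2–C3–C4–C4a(–O5–C6(=O)–C7–)C7a, C7a bonded to O1)
1. Retrosynthesis: cut the C16 chain (C2'=C3' by metathesis, C3–C1' by allylation of a C-3 peroxyketal); then, in one operation, O1–C7a and both bonds to the lactone carbonyl carbon (C7–C6, C6–O5); then the C-3 hydroperoxy ketal (ozonolysis), the vinyl group (Wittig) and C4–C4a's neighbour bond C4–C3 (epoxide opening).
2. Forward: an acyclic C8 dienol is built from a chiral-pool epoxide and its isopropenyl group is ozonised in methanol to an α-methoxy hydroperoxide. Both rings then close in one pot, the 1,2-dioxane first (peroxypalladation) and the γ-lactone second (CO taken up between C-7 and O5). The chain is joined last.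
3. Enabling feature: the vinyl group (C7a=C7) sits on the tertiary carbinol carbon C-4a. Its inner carbon is six atoms from the hydroperoxy oxygen (O–O–C3–C4–C4a–C7a), and its terminal CH2, once on palladium, is held next to the C-4a hydroxyl so that one CO completes the five-membered ring O5–C6–C7–C7a–C4a.
4. Stereochemistry: C-4a comes from (R)-2-methylglycidol and is never touched; C-7a is set in the cascade (cis ring fusion); C-3 is set by axial attack of allylsilane on the bicyclic peroxycarbenium ion, cis to the lactone oxygen.

Key step: step 5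

Remark: (R)-2-methylglycidol is taken as purchasable (Sharpless epoxidation product of 2-methylprop-2-en-1-ol); the C-3 (ketal) epimers of 10 and 14 are carried as mixtures because this centre is made planar again in step 6.

**Step 1**
Reactants: 1 (R)-2-methylglycidol; 2 isopropenylmagnesium bromide
Product: 3 (2S)-2,4-dimethylpent-4-ene-1,2-diol
Conditions: 2 (3 equiv), CuI (10 mol %), THF, −40 to 0 °C; aq NH4Cl
Reagents that add atoms: isopropenylmagnesium bromide, CC(=C)[Mg]Br
Why: Copper-catalysed Grignard opening of a 2,2-disubstituted epoxide takes place at the unsubstituted CH2 (SN2), so the quaternary carbinol centre keeps its configuration (the Payne rearrangement of the alkoxide is degenerate here); the first equivalent of 2 only deprotonates the hydroxyl.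

**Step 2**
Reactants: 3 (2S)-2,4-dimethylpent-4-ene-1,2-diol
Product: 4 (2S)-2-hydroxy-2,4-dimethylpent-4-enal
Conditions: (COCl)2, DMSO, CH2Cl2, −78 °C; Et3N, −78 to 0 °C
Reagents that add atoms: none
Why: Swern oxidation converts the primary alcohol to the aldehyde, the tertiary alcohol cannot be oxidised, activated DMSO does not cleave the 1,2-diol, and the quaternary α-centre cannot epimerise.

**Step 3**
Reactants: 4 (2S)-2-hydroxy-2,4-dimethylpent-4-enal; 5 methyltriphenylphosphonium bromide
Product: 6 (3S)-3,5-dimethylhexa-1,5-dien-3-ol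
Conditions: 5 (2.6 equiv), KOtBu (2.5 equiv), THF, 0 °C; then 4, −78 °C to rt
Reagents that add atoms: methyltriphenylphosphonium bromide, C[P+](c1ccccc1)(c1ccccc1)c1ccccc1.[Br-]
Why: Wittig methylenation of the α-hydroxy aldehyde (excess ylide absorbs the free hydroxyl) should give the vinyl carbinol without touching the quaternary stereocentre.

**Step 4**
Reactants: 6 (3S)-3,5-dimethylhexa-1,5-dien-3-ol; 7 ozone; 8 methanol
Product: 10 (3S)-5-hydroperoxy-5-methoxy-3-methylhex-1-en-3-ol (both C-5 epimers), via carbonyl oxide 9 (not isolated)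
Conditions: O3 (1.0 equiv, Sudan Red 7B end-point), CH2Cl2/MeOH 4:1, −78 °C; N2 purge, kept cold
Reagents that add atoms: ozone, [O-][O+]=O; methanol, CO
Why: Ozonolysis in methanol: ozone should add faster to the electron-richer 1,1-disubstituted alkene than to the vinyl group deactivated by the allylic oxygen, the primary ozonide splits into formaldehyde and the more substituted carbonyl oxide (Criegee intermediate), and methanol traps it as the α-methoxy hydroperoxide; the new ketal centre forms unselectively, which does not matter because it is ionised in step 6.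

**Step 5**
Reactants: 10 (3S)-5-hydroperoxy-5-methoxy-3-methylhex-1-en-3-ol; 11 carbon monoxide
Product: 14 (4aS,7aS)-3-methoxy-3,4a-dimethyltetrahydro-3H-furo[3,2-c][1,2]dioxin-6(4H)-one (both C-3 epimers), via alkylpalladium dioxane 12 (not isolated), via acylpalladium dioxane 13 (not isolated)
Conditions: Pd(OAc)2 (10 mol %), p-benzoquinone (1.5 equiv), CO (1 atm), THF, 0 °C to rt
Reagents that add atoms: carbon monoxide, [C-]#[O+]
Why: Proposed new method: Pd(OAc)2 binds the vinyl group, the hydroperoxy oxygen attacks its inner carbon anti to palladium (6-exo-trig peroxypalladation, closing the 1,2-dioxane) and leaves a CH2–Pd bond; CO then joins this CH2 to the carbonyl carbon while the neighbouring tertiary hydroxyl completes the lactone at palladium (CO insertion into Pd–O and C–C reductive elimination from the six-membered palladacycle, or insertion into Pd–C and acyl transfer to oxygen, lead to the same product), and benzoquinone returns zerovalent palladium to the divalent state. The closest known reaction types are the alkoxypalladation–carbonylation–lactonisation of alkene-diols to cis-fused bicyclic lactones and the Pd(OAc)2-catalysed cyclisation of unsaturated hydroperoxides to 1,2-dioxanes; new is a hydroperoxy ketal as the oxygen nucleophile in the carbonylative manifold. Ring closures: the dioxane by 6-exo-trig O–C bond formation, the γ-lactone as a five-membered ring through the CH2–C(=O) bond made at palladium. The new stereocentre C-7a is controlled by C-4a: in the chair transition state the C-4a methyl and the vinyl group should lie equatorial and the hydroxyl axial, which places OH and CH2Pd cis, the arrangement that lactonises readily to the cis-fused bicycle. The step needs 6-exo over 7-endo attack (secured by the more substituted inner alkene carbon), CO capture faster than β-hydride elimination (CO atmosphere, low temperature) and survival of the O–O bond (benzoquinone keeps zerovalent palladium scarce; no copper salts).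

**Step 6**
Reactants: 14 (4aS,7aS)-3-methoxy-3,4a-dimethyltetrahydro-3H-furo[3,2-c][1,2]dioxin-6(4H)-one; 15 allyltrimethylsilane
Product: 17 (3R,4aS,7aS)-3-allyl-3,4a-dimethyltetrahydro-3H-furo[3,2-c][1,2]dioxin-6(4H)-one, via peroxycarbenium ion 16 (not isolated)
Conditions: 15 (3 equiv), Me3SiOTf (0.5 equiv), CH2Cl2, −78 °C
Reagents that add atoms: allyltrimethylsilane, C=CC[Si](C)(C)C
Why: Hosomi–Sakurai allylation of a cyclic monoperoxyketal: either C-3 epimer ionises to the same peroxycarbenium ion, whose half-chair should hold the C-4a methyl and the C-7a CH2 pseudoequatorial and the C-4a lactone oxygen pseudoaxial, so that axial attack through a chair-like transition state brings the allyl group in cis to the lactone oxygen and trans to the C-4a methyl, giving the (3R) quaternary centre.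

**Step 7**
Reactants: 17 (3R,4aS,7aS)-3-allyl-3,4a-dimethyltetrahydro-3H-furo[3,2-c][1,2]dioxin-6(4H)-one; 18 pentadec-1-ene
Product: 19 (3R,4aS,7aS)-3-[(E)-hexadec-2-en-1-yl]-3,4a-dimethyltetrahydro-3H-furo[3,2-c][1,2]dioxin-6(4H)-one (the Z isomer is equally usable)
Conditions: 18 (5 equiv), second-generation Grubbs catalyst (H2IMes)(PCy3)Cl2Ru=CHPh (5 mol %), CH2Cl2, 40 °C
Reagents that add atoms: pentadec-1-ene, CCCCCCCCCCCCCC=C
Why: Olefin cross-metathesis of the terminal allyl group with excess pentadec-1-ene, driven by loss of ethylene; ruthenium alkylidenes tolerate dialkyl peroxides and lactones, and the alkene geometry is irrelevant.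

**Step 8**
Reactants: 19 (3R,4aS,7aS)-3-[(E)-hexadec-2-en-1-yl]-3,4a-dimethyltetrahydro-3H-furo[3,2-c][1,2]dioxin-6(4H)-one
Product: 20 (3R,4aS,7aS)-3-hexadecyl-3,4a-dimethyltetrahydro-3H-furo[3,2-c][1,2]dioxin-6(4H)-one (target)
Conditions: dipotassium azodicarboxylate (10 equiv), AcOH (20 equiv), CH2Cl2/MeOH, 0 °C to rt
Reagents that add atoms: none
Why: Diimide reduction adds H2 to the isolated alkene by concerted syn transfer without reducing the O–O bond or the lactone, and the weakly acidic medium avoids base-induced Kornblum–DeLaMare cleavage at C-7a–H; no stereocentre is affected.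

**Compound list**
1 | (R)-2-methylglycidol | C[C@@]1(CO)CO1 | starting material
2 | isopropenylmagnesium bromide | CC(=C)[Mg]Br | starting material
3 | (2S)-2,4-dimethylpent-4-ene-1,2-diol | C[C@](O)(CC(C)=C)CO | intermediate
4 | (2S)-2-hydroxy-2,4-dimethylpent-4-enal | C[C@](O)(CC(C)=C)C=O | intermediate
5 | methyltriphenylphosphonium bromide | C[P+](c1ccccc1)(c1ccccc1)c1ccccc1.[Br-] | starting material
6 | (3S)-3,5-dimethylhexa-1,5-dien-3-ol | C[C@](O)(CC(C)=C)C=C | intermediate
7 | ozone | [O-][O+]=O | starting material
8 | methanol | CO | starting material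
9 | carbonyl oxide formed at C-5 of 6 (not isolated) | C[C@](O)(CC(C)=[O+][O-])C=C | intermediate
10 | (3S)-5-hydroperoxy-5-methoxy-3-methylhex-1-en-3-ol, both C-5 epimers | C[C@](O)(CC(C)(OC)OO)C=C | intermediate
11 | carbon monoxide | [C-]#[O+] | starting material
12 | alkylpalladium dioxane (acetatopalladiomethyl on C-6 of the 1,2-dioxan-5-ol; not isolated) | COC1(C)C[C@](C)(O)[C@H](C[Pd]OC(C)=O)OO1 | intermediate
13 | acylpalladium dioxane (not isolated) | COC1(C)C[C@](C)(O)[C@H](CC(=O)[Pd]OC(C)=O)OO1 | intermediate
14 | (4aS,7aS)-3-methoxy-3,4a-dimethyltetrahydro-3H-furo[3,2-c][1,2]dioxin-6(4H)-one, both C-3 epimers | COC1(C)C[C@]2(C)OC(=O)C[C@@H]2OO1 | intermediate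
15 | allyltrimethylsilane | C=CC[Si](C)(C)C | starting material
16 | bicyclic peroxycarbenium ion (not isolated) | CC1=[O+]O[C@H]2CC(=O)O[C@@]2(C)C1 | intermediate
17 | (3R,4aS,7aS)-3-allyl-3,4a-dimethyltetrahydro-3H-furo[3,2-c][1,2]dioxin-6(4H)-one | C=CC[C@]1(C)C[C@]2(C)OC(=O)C[C@@H]2OO1 | intermediate
18 | pentadec-1-ene | CCCCCCCCCCCCCC=C | starting material
19 | (3R,4aS,7aS)-3-[(E)-hexadec-2-en-1-yl]-3,4a-dimethyltetrahydro-3H-furo[3,2-c][1,2]dioxin-6(4H)-one | CCCCCCCCCCCCC/C=C/C[C@]1(C)C[C@]2(C)OC(=O)C[C@@H]2OO1 | intermediate
20 | (3R,4aS,7aS)-3-hexadecyl-3,4a-dimethyltetrahydro-3H-furo[3,2-c][1,2]dioxin-6(4H)-one | CCCCCCCCCCCCCCCC[C@]1(C)C[C@]2(C)OC(=O)C[C@@H]2OO1 | target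

Total steps: 8. Longest linear sequence: 8 steps (from 1).

**Steps most likely to fail**

Step 5 (proposed new method). What may go wrong: reduction of the hydroperoxide by zerovalent palladium or CO with loss of the O–O bond, β-hydride elimination from the alkylpalladium before CO capture, or palladium-mediated oxidation of CO by the hydroperoxide. Fallback with known chemistry, from 10 back to 14: stoichiometric cycloperoxymercuration of 10 with Hg(OAc)2 in CH2Cl2 and anion exchange with KBr would give (5S,6R)-6-[(bromomercurio)methyl]-3-methoxy-3,5-dimethyl-1,2-dioxan-5-ol F1; transmetalation of this β-oxygenated alkylmercurial with Li2PdCl4 under CO (1 atm, THF) would give the acylpalladium species, which the cis tertiary hydroxyl captures to form 14.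

Step 4. What may go wrong: poor chemoselectivity of ozone between the two alkenes, with over-oxidation of the vinyl group. Fallback, from 6 back to 10: acetylation of the tertiary alcohol (Ac2O, DMAP, Et3N) would give (3S)-3,5-dimethylhexa-1,5-dien-3-yl acetate F2, whose vinyl group is further deactivated by the allylic ester; ozonolysis in CH2Cl2/MeOH would then give (3S)-5-hydroperoxy-5-methoxy-3-methylhex-1-en-3-yl acetate F3, and methanolysis (K2CO3, MeOH, 0 °C) would release 10.

Step 6. What may go wrong: poor facial selectivity in the attack on the peroxycarbenium ion, or heterolytic fragmentation of that ion before C–C bond formation. Fallback, from 1 back to 20, building the tertiary peroxide by radical chemistry with the whole chain in place: copper-catalysed opening of 1 with octadec-1-en-2-ylmagnesium bromide F4 (from 2-bromooctadec-1-ene and magnesium) would give (2S)-2-methyl-4-methylideneicosane-1,2-diol F5; Swern oxidation would give (2S)-2-hydroxy-2-methyl-4-methylideneicosanal F6 and Wittig methylenation (3S)-3-methyl-5-methylidenehenicos-1-en-3-ol F7; Isayama–Mukaiyama hydroperoxysilylation of the 1,1-disubstituted alkene (Co(acac)2, O2, Et3SiH) would give (3S)-3,5-dimethyl-5-(triethylsilylperoxy)henicos-1-en-3-ol F8 as both C-5 epimers; desilylation (Bu4NF, AcOH) would give (3S)-5-hydroperoxy-3,5-dimethylhenicos-1-en-3-ol F9; ring closure under the conditions of step 5 (this fallback is only needed when step 5 has worked) would give 20 together with (3S,4aS,7aS)-3-hexadecyl-3,4a-dimethyltetrahydro-3H-furo[3,2-c][1,2]dioxin-6(4H)-one F10, to be separated by chromatography.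

**Further compounds**
F1 | step 5 | (5S,6R)-6-[(bromomercurio)methyl]-3-methoxy-3,5-dimethyl-1,2-dioxan-5-ol | COC1(C)C[C@](C)(O)[C@H](C[Hg]Br)OO1
F2 | step 4 | (3S)-3,5-dimethylhexa-1,5-dien-3-yl acetate | CC(=O)O[C@@](C)(CC(C)=C)C=C
F3 | step 4 | (3S)-5-hydroperoxy-5-methoxy-3-methylhex-1-en-3-yl acetate | CC(=O)O[C@@](C)(CC(C)(OC)OO)C=C
F4 | step 6 | octadec-1-en-2-ylmagnesium bromide | C=C(CCCCCCCCCCCCCCCC)[Mg]Br
F5 | step 6 | (2S)-2-methyl-4-methylideneicosane-1,2-diol | C[C@](O)(CC(=C)CCCCCCCCCCCCCCCC)CO
F6 | step 6 | (2S)-2-hydroxy-2-methyl-4-methylideneicosanal | C[C@](O)(CC(=C)CCCCCCCCCCCCCCCC)C=O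
F7 | step 6 | (3S)-3-methyl-5-methylidenehenicos-1-en-3-ol | C[C@](O)(CC(=C)CCCCCCCCCCCCCCCC)C=C
F8 | step 6 | (3S)-3,5-dimethyl-5-(triethylsilylperoxy)henicos-1-en-3-ol | C[C@](O)(CC(C)(OO[Si](CC)(CC)CC)CCCCCCCCCCCCCCCC)C=C
F9 | step 6 | (3S)-5-hydroperoxy-3,5-dimethylhenicos-1-en-3-ol | C[C@](O)(CC(C)(OO)CCCCCCCCCCCCCCCC)C=C
F10 | step 6 | (3S,4aS,7aS)-3-hexadecyl-3,4a-dimethyltetrahydro-3H-furo[3,2-c][1,2]dioxin-6(4H)-one | CCCCCCCCCCCCCCCC[C@@]1(C)C[C@]2(C)OC(=O)C[C@@H]2OO1
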